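At 90.0 s the south-east run held 38.0% of its electrophile and 62.1% as product. These two entries sum to 100% of the charge, with each reading scattering by 0.5 percentage points, so at that reading the ledger of the electrophile, the smaller charge, needed no third line.

in all of them: electrophile 0.50 M

| run | nucleophile | remark | time |
|---|---|---|---|
| south-east | 2.8 equiv | run made earlier |  |
| Sunday's | 1.50 equiv |  | 3.0 min |
| Wednesday's | 2.00 equiv |  | 3.0 min |

south-east run (percent of the electrophile charged)

| time / s | electrophile / % | product / % |
|---|---|---|
| 10.0 | 78.2 | 21.8 |
| 12.0 | 76.2 | 23.6 |
| 20.0 | 66.2 | 32.6 |
| 30.0 | 59.5 | 41.7 |
| 50.0 | 49.6 | 51.2 |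
| 90.0 | 38.0 | 62.1 |

(each reading ± 0.5 percentage points)

1. part of the electrophile that has reacted at the end, Sunday's
2. part of the electrophile that has reacted at the end, Wednesday's
3. what raising the equivalents of nucleophile from its lowest to its highest value here does to the part of the electrophile that has reacted (changes below 5 percentage points count as none) (no change / it rises / it falls)

A closed ledger meant that one entry could carry the reckoning, so I took the natural logarithm of charged over remaining electrophile and divided it by the equivalents of nucleophile, and I called this the reach per equivalent. At 90.0 s it was 0.346. From 50.0 s to 90.0 s the logarithm grew by a factor of 1.38, while the square root of time gives 1.34. I therefore carried it by that root, and the reach per equivalent at 3.0 min came to 0.489. I then assumed, untested with a single run, that this figure holds at any equivalents, with the electrophile charge and time fixed. Multiplying by the equivalents and undoing the logarithm, I reckoned 52.0% reacted in Sunday's flask and 62.4% in Wednesday's, a rise of 10 points.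

The forecast, reading the curve as “strong product inhibition”, gave 60% and 68%, both higher than mine, and also said it rises.

Sunday's flask gave 49.8% and Wednesday's 61.3%, so the answer to the third question was "it rises", by 11 points.

    nucleophile + acid set free ⇌ protonated nucleophile, settled at all times (K = 390 M⁻¹)
    2 nucleophile → homo dimer (k = 0.00240 M⁻¹ s⁻¹)
    nucleophile ⇌ dormant form (K = 1.20, k = 0.0180 s⁻¹)
    electrophile + nucleophile → acid set free + product (k = 0.0210 M⁻¹ s⁻¹)

Sunday's flask ended with 10.7% of its nucleophile free, less than the 50% of its electrophile left. Read back from these results, the reach per equivalent was 0.460 in Sunday's flask and 0.475 in Wednesday's, against my 0.489.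

For Sunday's flask recharged with 6.00 equiv of nucleophile, my 0.489 leaves 5.32% of the electrophile at 3.0 min. The computed flask leaves 4.2%.

Readings and results stem from a simulated flask from invented constants, noise included.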